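**Plan**

- Retrosynthesis: remove five MOM ethers and one tert-butyl ester; cut the ring-B aryl–vinyl bond (Heck) to give a 3-aryloxy-6,7-dihydroxycoumarin bromide and the acrylate of (R)-danshensu; cut the lactone bond O1–C8a to give an acrylic acid with the catechol ring cis to CO2H; cut its C3=C4 alkene (Perkin) and the ArO–CH2 ether bond.
- Forward: ring B is differentiated first (MOM, Baeyer–Villiger, carboxymethylation), the acrylic acid is assembled and its geometry inverted by light, the coumarin lactone (the only ring made) closes at the anode, and the danshensu side chain is joined last.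
- Enabling feature: the 6,7-dihydroxy benzo ring is a catechol, and C8a (which carries O1) lies ortho to the side chain and para to the 6-OH, the position at which the derived o-quinone accepts a tethered carboxylate.
- Stereochemistry: the single stereocenter (R) is bought with danshensu and no bond to it is ever broken; the E cinnamate alkene comes from the Heck step.

Key step: step 7

Remark on the chemistry: in acids 8–11 the aryloxy oxygen outranks the carboxyl carbon, so Z means aryl trans to CO2H and E means aryl cis to CO2H; (R)-danshensu is taken as the commercial free acid.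

**Route**

Step 1
Reactants: 1 4-bromo-2-hydroxybenzaldehyde
Product: 2 4-bromo-2-(methoxymethoxy)benzaldehyde
Conditions: MOMCl, i-Pr2NEt, CH2Cl2, 0 °C to rt
Reagents that add atoms: chloromethyl methyl ether (MOMCl), COCCl
Why: Williamson-type O-alkylation of the phenoxide with the reactive α-chloro ether caps the oxygen meta to bromine, which is to end as the free ring-B hydroxyl.

Step 2
Reactants: 2 4-bromo-2-(methoxymethoxy)benzaldehyde
Product: 4 4-bromo-2-(methoxymethoxy)phenol, via aryl formate 3 (not isolated)
Conditions: mCPBA, CH2Cl2, 0 °C to rt; NaHCO3 wash; then Et3N (cat.), MeOH, rt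
Reagents that add atoms: 3-chloroperoxybenzoic acid (mCPBA), O=C(OO)c1cccc(Cl)c1
Why: Baeyer–Villiger oxidation of an ortho-alkoxybenzaldehyde proceeds with aryl migration to the formate, and mild methanolysis then frees the phenol para to bromine.

Step 3
Reactants: 4 4-bromo-2-(methoxymethoxy)phenol
Product: 5 2-[4-bromo-2-(methoxymethoxy)phenoxy]acetic acid
Conditions: ClCH2CO2H, NaOH, H2O, 90 °C; then cold aq. NaH2PO4/H3PO4 to pH 3
Reagents that add atoms: chloroacetic acid, OC(=O)CCl
Why: Williamson ether synthesis (SN2 of the phenoxide on chloroacetate) is the classical route to aryloxyacetic acids, and the MOM acetal tolerates hot alkali and a brief cold, mildly acidic work-up.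

Step 4
Reactants: 5 2-[4-bromo-2-(methoxymethoxy)phenoxy]acetic acid; 6 3,4-dihydroxybenzaldehyde
Product: 8 (Z)-3-(3,4-diacetoxyphenyl)-2-[4-bromo-2-(methoxymethoxy)phenoxy]acrylic acid, via 3,4-diacetoxybenzaldehyde 7 (not isolated)
Conditions: Ac2O, Et3N, rt then 105 °C; then H2O/THF, rt
Reagents that add atoms: acetic anhydride, CC(=O)OC(C)=O
Why: Perkin (Oglialoro) condensation, in which acetic anhydride acetylates the phenols of 6 to 7 and, with Et3N, brings about enolization of 5 and aldol-type addition to the aldehyde, after which elimination gives the thermodynamically favoured alkene with aryl trans to carboxyl while the basic medium spares the MOM acetal.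

Step 5
Reactants: 8 (Z)-3-(3,4-diacetoxyphenyl)-2-[4-bromo-2-(methoxymethoxy)phenoxy]acrylic acid
Product: 9 (E)-3-(3,4-diacetoxyphenyl)-2-[4-bromo-2-(methoxymethoxy)phenoxy]acrylic acid
Conditions: fac-Ir(ppy)3 (1 mol %), MeCN, 450 nm LEDs, rt, Ar; chromatography, recovered 8 re-irradiated
Reagents that add atoms: none
Why: Sensitized E/Z photoisomerization of a cinnamate, in which triplet energy transfer from the excited trivalent-iridium complex should be faster to planar, fully conjugated 8 than to 9, whose aryl ring is twisted out of conjugation by the cis carboxyl, so that 9 accumulates in the photostationary mixture.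

Step 6
Reactants: 9 (E)-3-(3,4-diacetoxyphenyl)-2-[4-bromo-2-(methoxymethoxy)phenoxy]acrylic acid
Product: 10 (E)-2-[4-bromo-2-(methoxymethoxy)phenoxy]-3-(3,4-dihydroxyphenyl)acrylic acid
Conditions: Et3N, degassed MeOH, 0 °C to rt, Ar, dark; then cold aq. NaH2PO4
Reagents that add atoms: none
Why: Amine-promoted methanolysis (transesterification) of the two aryl acetates is fast at or below room temperature, conditions under which the MOM acetal, the aryl bromide and the alkene geometry should be unaffected.

Step 7
Reactants: 10 (E)-2-[4-bromo-2-(methoxymethoxy)phenoxy]-3-(3,4-dihydroxyphenyl)acrylic acid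
Product: 13 3-[4-bromo-2-(methoxymethoxy)phenoxy]-6,7-dihydroxy-2H-chromen-2-one, via o-quinone 11 (not isolated), via dienone lactone 12 (not isolated)
Conditions: divided cell, graphite-felt anode, Pt cathode, 0.2 M NaOAc/AcOH buffer (pH 5)–MeCN 1:1, controlled potential at the foot of the catechol wave (about +0.4 V vs Ag/AgCl, to be fixed by cyclic voltammetry), 2 F/mol, rt, N2
Reagents that add atoms: none
Why: At the carbon anode the catechol of 10 loses two electrons and two protons to give o-quinone 11, in which C8a (ortho to the side chain, para to the former 3-hydroxyl) is the β-carbon of the C7=O/C8=C8a enone; the carboxylate, held cis to the ring by the E alkene, adds there to give dienone lactone 12, and loss of the C8a proton restores the aromatic 6,7-catechol of 13. The closest known reaction type is the intramolecular Michael addition of a carboxylate to an electrochemically or enzymatically generated o-quinone, as in the oxidative cyclization of cis-caffeic acid to esculetin and the anodic lactonization of dihydrocaffeic acid. The one new ring, the lactone O1–C2–C3–C4–C4a–C8a, closes in a 6-exo-trig mode, since O1 attacks C8a while the C8=C8a π bond stays outside the ring being formed. No stereocenter results, because the sp3 carbon C8a of 12 is flattened again on tautomerization. The step needs regioselectivity for C8a over C5, which the quinone supplies: C8a is the terminus of direct 1,4-addition, where oxygen and nitrogen nucleophiles add to 4-substituted o-quinones, whereas C5 is α to the C6 carbonyl and could only be reached by a cross-ring 1,6-addition. It also needs chemoselectivity, which the potential supplies: the catechol should oxidize well below the bromo-dialkoxy ring B and somewhat below the less electron-rich coumarin product, the charge is limited to 2 F/mol, the pH 5 buffer keeps the acid ionized and the MOM acetal intact, and the MOM cap leaves the carboxylate as the only internal nucleophile.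

Step 8
Reactants: 13 3-[4-bromo-2-(methoxymethoxy)phenoxy]-6,7-dihydroxy-2H-chromen-2-one
Product: 14 3-[4-bromo-2-(methoxymethoxy)phenoxy]-6,7-bis(methoxymethoxy)-2H-chromen-2-one
Conditions: MOMCl, i-Pr2NEt, CH2Cl2/DMF, 0 °C to rt
Reagents that add atoms: chloromethyl methyl ether (MOMCl), COCCl
Why: MOM protection of both phenols (Williamson-type alkylation) masks the catechol, which would otherwise bind palladium and oxidize under the basic Heck conditions, with groups that leave in the final acid step.

Step 9
Reactants: 15 (R)-3-(3,4-dihydroxyphenyl)-2-hydroxypropanoic acid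
Product: 16 tert-butyl (R)-3-(3,4-dihydroxyphenyl)-2-hydroxypropanoate
Conditions: Cl3CC(=NH)Ot-Bu (2.5 equiv), THF/cyclohexane, rt
Reagents that add atoms: tert-butyl 2,2,2-trichloroacetimidate, CC(C)(C)OC(=N)C(Cl)(Cl)Cl
Why: Imidate esterification, in which only the carboxylic acid is acidic enough to protonate the imidate and be tert-butylated, so the phenols and the secondary alcohol stay free without added Lewis acid and the stereocenter is not involved.

Step 10
Reactants: 16 tert-butyl (R)-3-(3,4-dihydroxyphenyl)-2-hydroxypropanoate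
Product: 17 tert-butyl (R)-3-[3,4-bis(methoxymethoxy)phenyl]-2-hydroxypropanoate
Conditions: MOMCl (2.2 equiv), K2CO3, acetone, 0 °C to rt
Reagents that add atoms: chloromethyl methyl ether (MOMCl), COCCl
Why: Williamson-type alkylation in which K2CO3 ionizes only the phenols, so the α-hydroxy ester oxygen stays free and the stereocenter untouched.

Step 11
Reactants: 17 tert-butyl (R)-3-[3,4-bis(methoxymethoxy)phenyl]-2-hydroxypropanoate
Product: 18 tert-butyl (R)-2-(acryloyloxy)-3-[3,4-bis(methoxymethoxy)phenyl]propanoate
Conditions: acryloyl chloride, Et3N, CH2Cl2 (trace BHT), −20 to 0 °C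
Reagents that add atoms: acryloyl chloride, C=CC(=O)Cl
Why: O-acylation of the secondary alcohol with an acid chloride forms the ester without breaking the C–O bond at the stereocenter, and the cold, weakly basic medium should not enolize the α-acyloxy ester, so the R configuration is retained.

Step 12
Reactants: 14 3-[4-bromo-2-(methoxymethoxy)phenoxy]-6,7-bis(methoxymethoxy)-2H-chromen-2-one; 18 tert-butyl (R)-2-(acryloyloxy)-3-[3,4-bis(methoxymethoxy)phenyl]propanoate
Product: 19 tert-butyl (R)-3-[3,4-bis(methoxymethoxy)phenyl]-2-{[(E)-3-{4-[(6,7-bis(methoxymethoxy)-2-oxo-2H-chromen-3-yl)oxy]-3-(methoxymethoxy)phenyl}acryloyl]oxy}propanoate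
Conditions: Pd2(dba)3 (2.5 mol %), [HP(t-Bu)3]BF4 (10 mol %), Cy2NMe, 1,4-dioxane, 80 °C
Reagents that add atoms: none
Why: Mizoroki–Heck reaction, in which zerovalent palladium carrying the bulky electron-rich phosphine inserts into the electron-rich C–Br bond, syn carbopalladation of the terminal acrylate and syn β-hydride elimination give the E cinnamate, and the hindered tertiary amine is too weak a base to epimerize the α-acyloxy ester or open the lactone.

Step 13
Reactants: 19 tert-butyl (R)-3-[3,4-bis(methoxymethoxy)phenyl]-2-{[(E)-3-{4-[(6,7-bis(methoxymethoxy)-2-oxo-2H-chromen-3-yl)oxy]-3-(methoxymethoxy)phenyl}acryloyl]oxy}propanoate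
Product: 20 (R)-3-(3,4-dihydroxyphenyl)-2-{[(E)-3-{4-[(6,7-dihydroxy-2-oxo-2H-chromen-3-yl)oxy]-3-hydroxyphenyl}acryloyl]oxy}propanoic acid
Conditions: TFA/CH2Cl2/H2O (10:10:1), 0 °C to rt, high dilution
Reagents that add atoms: none
Why: Acid-catalysed hydrolysis of the five aryl MOM acetals and E1-type loss of isobutene from the tert-butyl ester should occur under conditions to which the cinnamoyl ester, the coumarin lactone and the stereocenter (no bond to it broken, no base present) are inert.

**Compound list**

1 | 4-bromo-2-hydroxybenzaldehyde | O=Cc1ccc(Br)cc1O | starting material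
2 | 4-bromo-2-(methoxymethoxy)benzaldehyde | O=Cc1ccc(Br)cc1OCOC | intermediate
3 | 4-bromo-2-(methoxymethoxy)phenyl formate | O=COc1ccc(Br)cc1OCOC | intermediate
4 | 4-bromo-2-(methoxymethoxy)phenol | Oc1ccc(Br)cc1OCOC | intermediate
5 | 2-[4-bromo-2-(methoxymethoxy)phenoxy]acetic acid | OC(=O)COc1ccc(Br)cc1OCOC | intermediate
6 | 3,4-dihydroxybenzaldehyde | O=Cc1ccc(O)c(O)c1 | starting material
7 | 3,4-diacetoxybenzaldehyde | O=Cc1ccc(OC(C)=O)c(OC(C)=O)c1 | intermediate
8 | (Z)-3-(3,4-diacetoxyphenyl)-2-[4-bromo-2-(methoxymethoxy)phenoxy]acrylic acid (aryl trans to CO2H) | OC(=O)/C(Oc1ccc(Br)cc1OCOC)=C/c1ccc(OC(C)=O)c(OC(C)=O)c1 | intermediate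
9 | (E)-3-(3,4-diacetoxyphenyl)-2-[4-bromo-2-(methoxymethoxy)phenoxy]acrylic acid (aryl cis to CO2H) | OC(=O)/C(Oc1ccc(Br)cc1OCOC)=C\c1ccc(OC(C)=O)c(OC(C)=O)c1 | intermediate
10 | (E)-2-[4-bromo-2-(methoxymethoxy)phenoxy]-3-(3,4-dihydroxyphenyl)acrylic acid | OC(=O)/C(Oc1ccc(Br)cc1OCOC)=C\c1ccc(O)c(O)c1 | intermediate
11 | (E)-2-[4-bromo-2-(methoxymethoxy)phenoxy]-3-(3,4-dioxocyclohexa-1,5-dien-1-yl)acrylic acid (o-quinone) | OC(=O)/C(Oc1ccc(Br)cc1OCOC)=C\C1=CC(=O)C(=O)C=C1 | intermediate
12 | 3-[4-bromo-2-(methoxymethoxy)phenoxy]-7-hydroxy-8aH-chromene-2,6-dione (transient, racemic at C8a) | O=C1OC2C=C(O)C(=O)C=C2C=C1Oc1ccc(Br)cc1OCOC | intermediate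
13 | 3-[4-bromo-2-(methoxymethoxy)phenoxy]-6,7-dihydroxy-2H-chromen-2-one | O=c1oc2cc(O)c(O)cc2cc1Oc1ccc(Br)cc1OCOC | intermediate
14 | 3-[4-bromo-2-(methoxymethoxy)phenoxy]-6,7-bis(methoxymethoxy)-2H-chromen-2-one | O=c1oc2cc(OCOC)c(OCOC)cc2cc1Oc1ccc(Br)cc1OCOC | intermediate
15 | (R)-3-(3,4-dihydroxyphenyl)-2-hydroxypropanoic acid, (R)-danshensu | O[C@H](Cc1ccc(O)c(O)c1)C(=O)O | starting material
16 | tert-butyl (R)-3-(3,4-dihydroxyphenyl)-2-hydroxypropanoate | O[C@H](Cc1ccc(O)c(O)c1)C(=O)OC(C)(C)C | intermediate
17 | tert-butyl (R)-3-[3,4-bis(methoxymethoxy)phenyl]-2-hydroxypropanoate | O[C@H](Cc1ccc(OCOC)c(OCOC)c1)C(=O)OC(C)(C)C | intermediate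
18 | tert-butyl (R)-2-(acryloyloxy)-3-[3,4-bis(methoxymethoxy)phenyl]propanoate | C=CC(=O)O[C@H](Cc1ccc(OCOC)c(OCOC)c1)C(=O)OC(C)(C)C | intermediate
19 | tert-butyl (R)-3-[3,4-bis(methoxymethoxy)phenyl]-2-{[(E)-3-{4-[(6,7-bis(methoxymethoxy)-2-oxo-2H-chromen-3-yl)oxy]-3-(methoxymethoxy)phenyl}acryloyl]oxy}propanoate | O=C(/C=C/c1ccc(Oc2cc3cc(OCOC)c(OCOC)cc3oc2=O)c(OCOC)c1)O[C@H](Cc1ccc(OCOC)c(OCOC)c1)C(=O)OC(C)(C)C | intermediate
20 | (R)-3-(3,4-dihydroxyphenyl)-2-{[(E)-3-{4-[(6,7-dihydroxy-2-oxo-2H-chromen-3-yl)oxy]-3-hydroxyphenyl}acryloyl]oxy}propanoic acid (CNP0318082.1) | O=C(/C=C/c1ccc(Oc2cc3cc(O)c(O)cc3oc2=O)c(O)c1)O[C@H](Cc1ccc(O)c(O)c1)C(=O)O | target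

**Step count**

Total: 13 steps. Longest linear sequence: 10 steps (steps 1–8, 12, 13, from 4-bromo-2-hydroxybenzaldehyde).

**Steps most likely to fail**

Step 7 (anodic lactonization). The electrogenerated quinone may be intercepted by water, acetate or unoxidized catechol faster than the carboxylate closes, giving oligomers that passivate the carbon surface. The product catechol may also be oxidized further once the substrate runs low. The fallback sets out from acid 5 and returns at 13, and brings the lactone oxygen in with the aldehyde instead of creating it by oxidation. Perkin–Oglialoro condensation of 5 with commercial 2,4,5-trihydroxybenzaldehyde (O=Cc1cc(O)c(O)cc1O; Ac2O, Et3N, 110 °C) should give 6,7-diacetoxy-3-[4-bromo-2-(methoxymethoxy)phenoxy]-2H-chromen-2-one F1 directly, by O-acetylation, aldol condensation and lactonization onto the ortho oxygen. Et3N in MeOH then removes the two acetates to give 13.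

Step 5 (photoisomerization). The photostationary mixture may stay rich in 8, the aryl vinyl ether may photocyclize onto ring B on long irradiation, the excited sensitizer may reduce the C–Br bond, or 9 may revert to 8 during isolation. The fallback sets out from phenol 4 and aldehyde 6 and returns at 10, setting the geometry by a kinetically controlled olefination; it also bypasses steps 3, 4 and 6 should the Perkin condensation be the weak point. Diazo transfer (4-acetamidobenzenesulfonyl azide, DBU, MeCN) onto commercial methyl bis(2,2,2-trifluoroethoxy)phosphorylacetate gives methyl 2-[bis(2,2,2-trifluoroethoxy)phosphoryl]-2-diazoacetate F2. Rh2(OAc)4-catalysed O–H insertion of F2 into phenol 4 (toluene, 80 °C) gives methyl 2-[bis(2,2,2-trifluoroethoxy)phosphoryl]-2-[4-bromo-2-(methoxymethoxy)phenoxy]acetate F3. Aldehyde 6 is silylated (TBSCl, imidazole, DMF) to 3,4-bis(tert-butyldimethylsilyloxy)benzaldehyde F4. Still–Gennari olefination of F4 with F3 (KN(SiMe3)2, 18-crown-6, THF, −78 °C) should place the aryl group cis to the ester in methyl (E)-2-[4-bromo-2-(methoxymethoxy)phenoxy]-3-[3,4-bis(tert-butyldimethylsilyloxy)phenyl]acrylate F5, by analogy with α-alkyl and α-halo reagents of this type. LiOH in degassed aqueous THF then cleaves the methyl ester and both aryl silyl ethers to give 10.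

Step 13 (global deprotection). Formaldehyde and tert-butyl cation liberated in the acid may be captured by the electron-rich catechol rings (hydroxymethylation, methylene bridging, tert-butylation), or the cinnamoyl ester may be cleaved on prolonged exposure. The fallback sets out from 19 and returns at 20, unmasking in two stages so that no free formaldehyde is formed. ZnBr2 with n-PrSH in CH2Cl2 (0 °C, minutes) transfers the five methoxymethyl groups to sulfur and should leave tert-butyl (R)-3-(3,4-dihydroxyphenyl)-2-{[(E)-3-{4-[(6,7-dihydroxy-2-oxo-2H-chromen-3-yl)oxy]-3-hydroxyphenyl}acryloyl]oxy}propanoate F6. Brief treatment with TFA in CH2Cl2 then removes only the tert-butyl ester to give 20.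

**Further compounds**

F1 | step 7 | 6,7-diacetoxy-3-[4-bromo-2-(methoxymethoxy)phenoxy]-2H-chromen-2-one | O=c1oc2cc(OC(C)=O)c(OC(C)=O)cc2cc1Oc1ccc(Br)cc1OCOC
F2 | step 5 | methyl 2-[bis(2,2,2-trifluoroethoxy)phosphoryl]-2-diazoacetate | COC(=O)C(=[N+]=[N-])P(=O)(OCC(F)(F)F)OCC(F)(F)F
F3 | step 5 | methyl 2-[bis(2,2,2-trifluoroethoxy)phosphoryl]-2-[4-bromo-2-(methoxymethoxy)phenoxy]acetate | COC(=O)C(Oc1ccc(Br)cc1OCOC)P(=O)(OCC(F)(F)F)OCC(F)(F)F
F4 | step 5 | 3,4-bis(tert-butyldimethylsilyloxy)benzaldehyde | O=Cc1ccc(O[Si](C)(C)C(C)(C)C)c(O[Si](C)(C)C(C)(C)C)c1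
F5 | step 5 | methyl (E)-2-[4-bromo-2-(methoxymethoxy)phenoxy]-3-[3,4-bis(tert-butyldimethylsilyloxy)phenyl]acrylate | COC(=O)/C(Oc1ccc(Br)cc1OCOC)=C\c1ccc(O[Si](C)(C)C(C)(C)C)c(O[Si](C)(C)C(C)(C)C)c1
F6 | step 13 | tert-butyl (R)-3-(3,4-dihydroxyphenyl)-2-{[(E)-3-{4-[(6,7-dihydroxy-2-oxo-2H-chromen-3-yl)oxy]-3-hydroxyphenyl}acryloyl]oxy}propanoate | O=C(/C=C/c1ccc(Oc2cc3cc(O)c(O)cc3oc2=O)c(O)c1)O[C@H](Cc1ccc(O)c(O)c1)C(=O)OC(C)(C)C
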